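**Plan**

- Cuts (1-oxaspiro[2.5]octane numbering): the dienone C(=O)–CH= bond, the furyl–C(=O) bond, the glycidate (back to a C-3 ketone), the C-8 methyl, and last C-4–C-5 and C-7–C-8 of the cyclohexane in one operation.
- Enabling feature: the spiro carbon C-3 is flanked by two acyl-bearing quaternary ring carbons (C-4 and C-8), which is a masked 2,4-disubstituted 3-oxoglutarate (a 1,3-bis-enolate). C-5 carries CH(OH)CH3 γ to the C-4 acyl carbon (enolate plus epoxide), and C-6/C-7 is a plain ethylene (primary iodide).
- Forward: the cyclohexanone ring and a trans-fused γ-lactone (a temporary ring that masks the C-4 acyl group and the alcohol) arise together in the annulation. Then follow the lactol acetal, the C-8 methyl, the spiro-epoxide and the furyl ketone; the separately made pyranone ring is joined last.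
- Stereochemistry: C-5 and the carbinol carbon come from a catalytic asymmetric epoxidation (inversion and retention in the annulation). C-4 comes from the chelated chair transition state. C-8, C-3 and C-2 come from attack anti to the axial angular methyl of the rigid trans-fused bicycle. The alkene geometry comes from syn-carbopalladation.

Key step: step 5

Remark: positions that are stereochemically mobile in the intermediates (the enolisable carbon next to the thioester before its methylation, and the lactol, acetal and transient carbinol carbons) form as mixtures that converge later and are drawn without configuration.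

**Step 1**
Reactants: 1 pent-3-yn-1-ol
Product: 2 (Z)-pent-3-en-1-ol
Conditions: H2 (1 atm), Pd/CaCO3 poisoned with Pb(OAc)2, quinoline, MeOH, 23 °C
Reagents that add atoms: none
Why: Lindlar semi-hydrogenation (syn addition of H2 on the poisoned Pd surface) gives the (Z)-alkene needed for a cis-epoxide and stops before over-reduction.

**Step 2**
Reactants: 2 (Z)-pent-3-en-1-ol
Product: 3 2-[(2S,3R)-3-methyloxiran-2-yl]ethan-1-ol
Conditions: VO(Oi-Pr)3 (2 mol%), chiral C2-symmetric bis-hydroxamic acid ligand (N,N'-dihydroxy-N,N'-bis(diarylacetyl)-trans-cyclohexane-1,2-diamine, the antipode that delivers the (2S,3R)-epoxide, 4 mol%), cumene hydroperoxide, toluene, 23 °C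
Reagents that add atoms: cumene hydroperoxide, CC(C)(OO)c1ccccc1
Why: Vanadium-catalysed asymmetric epoxidation of a homoallylic alcohol with a chiral bis-hydroxamic acid ligand transfers oxygen stereospecifically to the (Z)-alkene from the face fixed by the ligand-bound alkoxide, which sets both epoxide carbons in one event.

**Step 3**
Reactants: 3 2-[(2S,3R)-3-methyloxiran-2-yl]ethan-1-ol
Product: 4 (2S,3R)-2-(2-iodoethyl)-3-methyloxirane
Conditions: I2, PPh3, imidazole, CH2Cl2, 0 °C
Reagents that add atoms: iodine, II
Why: Appel-type iodination converts the primary alcohol into the iodide by SN2 at a non-stereogenic carbon, and the imidazole buffer should leave the cis-epoxide and its two stereocentres intact.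

**Step 4**
Reactants: 5 methyl 2-methyl-3-oxobutanoate (racemic, 2 equiv); 6 S-ethyl carbonochloridothioate
Product: 7 methyl 5-(ethylsulfanyl)-2-methyl-3,5-dioxopentanoate
Conditions: LiN(i-Pr)2 (4.1 equiv), THF, −78 → 0 °C; then 6 (1 equiv), −78 °C; aq. NH4Cl
Reagents that add atoms: none
Why: γ-Acylation of a β-keto ester dianion (Weiler dianion chemistry), in which the terminal and most basic carbanion of the dilithio derivative of 5 attacks the chlorothioformate while the second equivalent of dianion absorbs the proton of the more acidic product.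

**Step 5**
Reactants: 7 methyl 5-(ethylsulfanyl)-2-methyl-3,5-dioxopentanoate (1.2 equiv); 4 (2S,3R)-2-(2-iodoethyl)-3-methyloxirane
Product: 9 S-ethyl (3R,3aS,7aR)-3,7a-dimethyl-1,7-dioxooctahydro-2-benzofuran-6-carbothioate (C-6 epimers and enol), via epoxy keto ester 8 (not isolated)
Conditions: NaH (1.1 equiv), THF/DMPU (5:1), 0 → 23 °C; then LiN(i-Pr)2 (2.1 equiv), −78 → 40 °C; aq. NH4Cl
Reagents that add atoms: none
Why: Sodium hydride forms the enolate at the most acidic and least hindered carbon of 7 (the CH2 between thioester and ketone), which displaces the primary iodide of 4 to give 8; the second base then generates the 2,4-dianion, whose methyl-bearing, more basic carbon opens the epoxide at its near carbon by SN2, and the alkoxide set free acylates itself on the neighbouring methyl ester. The closest known reactions are the α,α'-cycloalkylation of acetonedicarboxylates with 1,3-dielectrophiles and the malonate–epichlorohydrin alkylation/epoxide-opening/lactonisation sequence. The cyclohexanone closes by 6-exo-tet C-alkylation of the enolate (allowed in both the enolendo and the enolexo sense) and the lactone by 5-exo-trig acyl substitution. C-3a arises from the (2S)-epoxide carbon with inversion and C-3 keeps the (3R) configuration of 4, while the quaternary C-7a is set by a chair-like transition state in which the lithium-chelated, U-shaped enolate turns its methyl group axial and its ester equatorial and the epoxide arm sits equatorial, which gives the trans ring fusion; C-6 remains enolisable and is fixed in step 7. The step needs C-4 of 7 to be alkylated before C-2, the iodide to react before the epoxide, attack at the near epoxide carbon and C- over O-alkylation, which should be secured by the acidity gap between the two sites, the far higher SN2 rate of a primary iodide, the six- versus seven-membered transition state and the lithium dianion reacting at its most basic carbon. Because the product is held as the enolate of its β-keto thioester, the liberated methoxide is buffered and the ketone is shielded from retro-Claisen cleavage.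

**Step 6**
Reactants: 9 S-ethyl (3R,3aS,7aR)-3,7a-dimethyl-1,7-dioxooctahydro-2-benzofuran-6-carbothioate
Product: 11 S-ethyl (3R,3aS,7aS)-1-methoxy-3,7a-dimethyl-7-oxooctahydro-2-benzofuran-6-carbothioate (anomers and C-6 epimers), via lactol 10 (not isolated)
Conditions: NaN(SiMe3)2 (1.05 equiv), THF, −78 °C; i-Bu2AlH (1.5 equiv), −78 °C; aq. potassium sodium tartrate; then MeOH, PPTS (cat.), 23 °C
Reagents that add atoms: methanol, CO
Why: Chemoselective lactone-to-lactol reduction in which the β-keto thioester is first masked as its sodium enolate, which i-Bu2AlH does not reduce, after which acid-catalysed acetalisation with methanol locks the lactol as a methyl acetal that freezes the trans-fused bicycle (the acetal carbon is an inconsequential anomeric mixture).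

**Step 7**
Reactants: 11 S-ethyl (3R,3aS,7aS)-1-methoxy-3,7a-dimethyl-7-oxooctahydro-2-benzofuran-6-carbothioate
Product: 12 S-ethyl (3R,3aS,6R,7aS)-1-methoxy-3,6,7a-trimethyl-7-oxooctahydro-2-benzofuran-6-carbothioate
Conditions: K2CO3, MeI, acetone, 23 °C
Reagents that add atoms: iodomethane, CI
Why: C-Alkylation of a β-keto thioester enolate with MeI, in which the trans ring fusion holds the angular C-7a methyl axial so that the electrophile should enter C-6 from the opposite face and give the quaternary centre with its methyl anti to the angular methyl and the thioester axial.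

**Step 8**
Reactants: 12 S-ethyl (3R,3aS,6R,7aS)-1-methoxy-3,6,7a-trimethyl-7-oxooctahydro-2-benzofuran-6-carbothioate; 13 methyl chloroacetate (3 equiv)
Product: 14 methyl (3R,3aS,3'S,6R,7S,7aR)-6-[(ethylsulfanyl)carbonyl]-1-methoxy-3,6,7a-trimethylhexahydro-1H-spiro[2-benzofuran-7,2'-oxirane]-3'-carboxylate
Conditions: NaN(SiMe3)2 (3 equiv), THF, −78 → 0 °C
Reagents that add atoms: none
Why: Darzens glycidic ester condensation on the only ketone present, in which the chloroacetate enolate attacks C-7 along the axial trajectory anti to the two axial α-substituents (angular methyl and thioester), the alkoxide displaces chloride so that the epoxide oxygen is equatorial, and the reversible aldol step should channel material to the glycidate whose ester points to the smaller equatorial C-6 methyl.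

**Step 9**
Reactants: 14 methyl (3R,3aS,3'S,6R,7S,7aR)-6-[(ethylsulfanyl)carbonyl]-1-methoxy-3,6,7a-trimethylhexahydro-1H-spiro[2-benzofuran-7,2'-oxirane]-3'-carboxylate; 15 furan-3-ylboronic acid (2 equiv)
Product: 16 methyl (3R,3aS,3'S,6R,7S,7aR)-6-(furan-3-carbonyl)-1-methoxy-3,6,7a-trimethylhexahydro-1H-spiro[2-benzofuran-7,2'-oxirane]-3'-carboxylate
Conditions: Pd2(dba)3 (5 mol%), P(2-furyl)3 (20 mol%), Cu(O2C-C4H3S) (copper thiophene-2-carboxylate, 2 equiv), THF, 50 °C
Reagents that add atoms: none
Why: Liebeskind–Srogl coupling of the thioester with the boronic acid (zerovalent palladium, copper carboxylate as thiophile) forms the 3-furyl ketone under neutral conditions that spare the epoxide, the methyl ester and the acetal, and no stereocentre is touched.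

**Step 10**
Reactants: 16 methyl (3R,3aS,3'S,6R,7S,7aR)-6-(furan-3-carbonyl)-1-methoxy-3,6,7a-trimethylhexahydro-1H-spiro[2-benzofuran-7,2'-oxirane]-3'-carboxylate
Product: 17 methyl (3R,3aS,3'S,6R,7S,7aR)-6-(furan-3-carbonyl)-1-hydroxy-3,6,7a-trimethylhexahydro-1H-spiro[2-benzofuran-7,2'-oxirane]-3'-carboxylate (lactol, anomers)
Conditions: p-TsOH·H2O (cat.), acetone/H2O (4:1), 40 °C
Reagents that add atoms: water, O
Why: Mild acid hydrolysis of the cyclic methyl acetal through its oxocarbenium ion frees the lactol, and the electron-poor glycidic epoxide and the 3-acylfuran should be far less acid-sensitive than the acetal when the acid has a non-nucleophilic counter-ion.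

**Step 11**
Reactants: 18 (Z)-3-iodoprop-2-enoic acid; 19 2-methylbut-3-yn-2-ol
Product: 20 2-methylbut-3-yn-2-yl (Z)-3-iodoprop-2-enoate
Conditions: DCC, DMAP (10 mol%), CH2Cl2, 0 → 23 °C
Reagents that add atoms: none
Why: Steglich esterification (DCC activation, DMAP acyl transfer) acylates the tertiary propargylic alcohol at low temperature and should not isomerise the (Z)-iodoalkene.

**Step 12**
Reactants: 20 2-methylbut-3-yn-2-yl (Z)-3-iodoprop-2-enoate
Product: 21 (5E)-5-(iodomethylidene)-6,6-dimethyl-5,6-dihydro-2H-pyran-2-one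
Conditions: Pd2(dba)3 (5 mol%), dppf (12 mol%), toluene, 90 °C
Reagents that add atoms: none
Why: Palladium-catalysed intramolecular alkyne carboiodination, in which oxidative addition of the alkenyl iodide to zerovalent palladium, 6-exo-dig syn-carbopalladation of the alkyne and C–I reductive elimination close the pyranone ring and place iodine cis to the ring alkene, which is the (E)-alkylidene geometry of the target.

**Step 13**
Reactants: 17 methyl (3R,3aS,3'S,6R,7S,7aR)-6-(furan-3-carbonyl)-1-hydroxy-3,6,7a-trimethylhexahydro-1H-spiro[2-benzofuran-7,2'-oxirane]-3'-carboxylate; 21 (5E)-5-(iodomethylidene)-6,6-dimethyl-5,6-dihydro-2H-pyran-2-one (2 equiv)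
Product: 22 methyl (2S,3S,4S,5S,8R)-8-(furan-3-carbonyl)-4-[(2E)-2-(2,2-dimethyl-6-oxo-2H-pyran-3(6H)-ylidene)-1-hydroxyethyl]-5-[(1R)-1-hydroxyethyl]-4,8-dimethyl-1-oxaspiro[2.5]octane-2-carboxylate (carbinol epimers)
Conditions: CrCl2 (6 equiv), NiCl2 (2 mol%), DMSO/THF, 23 °C
Reagents that add atoms: none
Why: Nozaki–Hiyama–Kishi coupling, in which the alkenylchromium species made from 21 adds with retention of alkene geometry only to the aldehyde in equilibrium with lactol 17 and tolerates the ketone, esters, epoxide and free hydroxyl, while the new carbinol centre is removed in step 14.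

**Step 14**
Reactants: 22 methyl (2S,3S,4S,5S,8R)-8-(furan-3-carbonyl)-4-[(2E)-2-(2,2-dimethyl-6-oxo-2H-pyran-3(6H)-ylidene)-1-hydroxyethyl]-5-[(1R)-1-hydroxyethyl]-4,8-dimethyl-1-oxaspiro[2.5]octane-2-carboxylate
Product: 23 methyl (2S,3R,4R,5S,8R)-4-[(2E)-2-(2,2-dimethyl-6-oxo-2H-pyran-3(6H)-ylidene)acetyl]-8-(furan-3-carbonyl)-5-[(1R)-1-hydroxyethyl]-4,8-dimethyl-1-oxaspiro[2.5]octane-2-carboxylate (CNP0293135.1)
Conditions: MnO2 (20 equiv), CH2Cl2, 23 °C
Reagents that add atoms: none
Why: MnO2 oxidises only the doubly allylic alcohol to the cross-conjugated dienone and leaves the saturated secondary alcohol, which completes the target.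

**Compound list**

1 | pent-3-yn-1-ol | CC#CCCO | starting material
2 | (Z)-pent-3-en-1-ol | C/C=C\CCO | intermediate
3 | 2-[(2S,3R)-3-methyloxiran-2-yl]ethan-1-ol | OCC[C@@H]1O[C@@H]1C | intermediate
4 | (2S,3R)-2-(2-iodoethyl)-3-methyloxirane | ICC[C@@H]1O[C@@H]1C | intermediate
5 | methyl 2-methyl-3-oxobutanoate (racemic) | CC(=O)C(C)C(=O)OC | starting material
6 | S-ethyl carbonochloridothioate | CCSC(Cl)=O | starting material
7 | methyl 5-(ethylsulfanyl)-2-methyl-3,5-dioxopentanoate | CCSC(=O)CC(=O)C(C)C(=O)OC | intermediate
8 | methyl 4-[(ethylsulfanyl)carbonyl]-2-methyl-6-[(2S,3R)-3-methyloxiran-2-yl]-3-oxohexanoate (C-2 and C-4 epimers) | CCSC(=O)C(CC[C@@H]1O[C@@H]1C)C(=O)C(C)C(=O)OC | intermediate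
9 | S-ethyl (3R,3aS,7aR)-3,7a-dimethyl-1,7-dioxooctahydro-2-benzofuran-6-carbothioate (trans-fused; C-6 epimers and enol) | CCSC(=O)C1CC[C@@H]2[C@@H](C)OC(=O)[C@@]2(C)C1=O | intermediate
10 | S-ethyl (3R,3aS,7aS)-1-hydroxy-3,7a-dimethyl-7-oxooctahydro-2-benzofuran-6-carbothioate (lactol; anomers and C-6 epimers) | CCSC(=O)C1CC[C@@H]2[C@@H](C)OC(O)[C@@]2(C)C1=O | intermediate
11 | S-ethyl (3R,3aS,7aS)-1-methoxy-3,7a-dimethyl-7-oxooctahydro-2-benzofuran-6-carbothioate (anomers and C-6 epimers) | CCSC(=O)C1CC[C@@H]2[C@@H](C)OC(OC)[C@@]2(C)C1=O | intermediate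
12 | S-ethyl (3R,3aS,6R,7aS)-1-methoxy-3,6,7a-trimethyl-7-oxooctahydro-2-benzofuran-6-carbothioate (anomers) | CCSC(=O)[C@]1(C)CC[C@@H]2[C@@H](C)OC(OC)[C@@]2(C)C1=O | intermediate
13 | methyl chloroacetate | COC(=O)CCl | starting material
14 | methyl (3R,3aS,3'S,6R,7S,7aR)-6-[(ethylsulfanyl)carbonyl]-1-methoxy-3,6,7a-trimethylhexahydro-1H-spiro[2-benzofuran-7,2'-oxirane]-3'-carboxylate (anomers) | CCSC(=O)[C@]1(C)CC[C@@H]2[C@@H](C)OC(OC)[C@@]2(C)[C@]13O[C@@H]3C(=O)OC | intermediate
15 | furan-3-ylboronic acid | OB(O)c1ccoc1 | starting material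
16 | methyl (3R,3aS,3'S,6R,7S,7aR)-6-(furan-3-carbonyl)-1-methoxy-3,6,7a-trimethylhexahydro-1H-spiro[2-benzofuran-7,2'-oxirane]-3'-carboxylate (anomers) | O=C(c1ccoc1)[C@]2(C)CC[C@@H]3[C@@H](C)OC(OC)[C@@]3(C)[C@]24O[C@@H]4C(=O)OC | intermediate
17 | methyl (3R,3aS,3'S,6R,7S,7aR)-6-(furan-3-carbonyl)-1-hydroxy-3,6,7a-trimethylhexahydro-1H-spiro[2-benzofuran-7,2'-oxirane]-3'-carboxylate (lactol, anomers) | O=C(c1ccoc1)[C@]2(C)CC[C@@H]3[C@@H](C)OC(O)[C@@]3(C)[C@]24O[C@@H]4C(=O)OC | intermediate
18 | (Z)-3-iodoprop-2-enoic acid | OC(=O)/C=C\I | starting material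
19 | 2-methylbut-3-yn-2-ol | CC(C)(O)C#C | starting material
20 | 2-methylbut-3-yn-2-yl (Z)-3-iodoprop-2-enoate | I/C=C\C(=O)OC(C)(C)C#C | intermediate
21 | (5E)-5-(iodomethylidene)-6,6-dimethyl-5,6-dihydro-2H-pyran-2-one | I/C=C1\C=CC(=O)OC1(C)C | intermediate
22 | methyl (2S,3S,4S,5S,8R)-8-(furan-3-carbonyl)-4-[(2E)-2-(2,2-dimethyl-6-oxo-2H-pyran-3(6H)-ylidene)-1-hydroxyethyl]-5-[(1R)-1-hydroxyethyl]-4,8-dimethyl-1-oxaspiro[2.5]octane-2-carboxylate (carbinol epimers) | COC(=O)[C@H]1O[C@@]12[C@](C)(C(=O)c1ccoc1)CC[C@H]([C@@H](C)O)[C@@]2(C)C(O)/C=C1\C=CC(=O)OC1(C)C | intermediate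
23 | methyl (2S,3R,4R,5S,8R)-4-[(2E)-2-(2,2-dimethyl-6-oxo-2H-pyran-3(6H)-ylidene)acetyl]-8-(furan-3-carbonyl)-5-[(1R)-1-hydroxyethyl]-4,8-dimethyl-1-oxaspiro[2.5]octane-2-carboxylate | COC(=O)[C@H]1O[C@@]12[C@](C)(C(=O)c1ccoc1)CC[C@H]([C@@H](C)O)[C@@]2(C)C(=O)/C=C1\C=CC(=O)OC1(C)C | target

**Step count**

Total step count: 14. Longest linear sequence: 11 steps (steps 1, 2, 3, 5, 6, 7, 8, 9, 10, 13 and 14).

**Steps most likely to fail**

Step 5. The ring closure may go through the enolate oxygen instead of carbon (cyclic enol ether formation), the hindered enolate may fail to open the epoxide, or facial selectivity at the quaternary carbon may be poor. The fallback uncouples the two bond formations and replaces the anionic closure by electrophile activation. It sets out from 8, isolated after the sodium hydride stage alone. A Lewis acid (Sc(OTf)3 or SnCl4, CH2Cl2, −78 → 0 °C) activates the epoxide so that the neutral enol of the β-keto ester attacks through carbon, as in cationic epoxy β-keto ester cyclisations, with inversion at the epoxide carbon. This should give methyl (1R,2S)-5-[(ethylsulfanyl)carbonyl]-2-[(1R)-1-hydroxyethyl]-1-methyl-6-oxocyclohexane-1-carboxylate F1, which p-TsOH in toluene lactonises, and the route is rejoined at 9.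

Step 8. The chloroacetate enolate may not add to the doubly neopentyl ketone (reversal of the aldol step), or the aldolate may fragment by retro-Claisen cleavage before it closes. The fallback builds the glycidate from a small nucleophile that adds irreversibly and sets out from 12. Vinylmagnesium bromide with CeCl3 (THF, −78 °C, axial attack as before, ketone addition expected to outpace attack on the hindered thioester) should give the tertiary allylic alcohol F2. Hydroxyl-directed epoxidation (VO(acac)2, t-BuOOH, CH2Cl2) should give the epoxy alcohol F3. Payne rearrangement (NaH, THF) moves the oxirane onto the ring carbon with inversion at the former vinyl CH and should give the spiro-epoxy primary alcohol F4. Oxidation (TEMPO, PhI(OAc)2, MeCN/H2O) should give the glycidic acid F5, and Me3SiCHN2 in MeOH/toluene returns the route to 14.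

Step 9. Oxidative addition and transmetalation at the axial, neopentyl thioester may be too slow, so that the boronic acid is consumed by protodeboronation. The fallback makes the ketone from the aldehyde and sets out from 14. Fukuyama reduction (Et3SiH, Pd/C, acetone, 23 °C) should give the aldehyde F6. 3-Furyllithium (from 3-bromofuran and n-BuLi, THF, −78 °C) should add to the aldehyde much faster than to the hindered glycidic ester and give the furyl carbinol F7. Dess–Martin periodinane (CH2Cl2, NaHCO3) then oxidises it, and the route is rejoined at 16.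

**Further compounds**

F1 | step 5 | methyl (1R,2S)-5-[(ethylsulfanyl)carbonyl]-2-[(1R)-1-hydroxyethyl]-1-methyl-6-oxocyclohexane-1-carboxylate (C-5 epimers) | CCSC(=O)C1CC[C@H]([C@@H](C)O)[C@@](C)(C(=O)OC)C1=O
F2 | step 8 | S-ethyl 7-ethenyl-7-hydroxy-1-methoxy-3,6,7a-trimethyloctahydro-2-benzofuran-6-carbothioate (other centres as in 12; vinyl axial and anti to the 7a-methyl) | CCSC(=O)[C@]1(C)CC[C@@H]2[C@@H](C)OC(OC)[C@@]2(C)[C@@]1(O)C=C
F3 | step 8 | S-ethyl 7-hydroxy-1-methoxy-3,6,7a-trimethyl-7-(oxiran-2-yl)octahydro-2-benzofuran-6-carbothioate (other centres as in F2; oxirane CH as drawn) | CCSC(=O)[C@]1(C)CC[C@@H]2[C@@H](C)OC(OC)[C@@]2(C)[C@@]1(O)[C@@H]3CO3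
F4 | step 8 | S-ethyl 3'-(hydroxymethyl)-1-methoxy-3,6,7a-trimethylhexahydro-1H-spiro[2-benzofuran-7,2'-oxirane]-6-carbothioate (configured as 14) | CCSC(=O)[C@]1(C)CC[C@@H]2[C@@H](C)OC(OC)[C@@]2(C)[C@]13O[C@@H]3CO
F5 | step 8 | 6-[(ethylsulfanyl)carbonyl]-1-methoxy-3,6,7a-trimethylhexahydro-1H-spiro[2-benzofuran-7,2'-oxirane]-3'-carboxylic acid (configured as 14) | CCSC(=O)[C@]1(C)CC[C@@H]2[C@@H](C)OC(OC)[C@@]2(C)[C@]13O[C@@H]3C(=O)O
F6 | step 9 | methyl 6-formyl-1-methoxy-3,6,7a-trimethylhexahydro-1H-spiro[2-benzofuran-7,2'-oxirane]-3'-carboxylate (configured as 14) | O=C[C@]1(C)CC[C@@H]2[C@@H](C)OC(OC)[C@@]2(C)[C@]13O[C@@H]3C(=O)OC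
F7 | step 9 | methyl 6-[furan-3-yl(hydroxy)methyl]-1-methoxy-3,6,7a-trimethylhexahydro-1H-spiro[2-benzofuran-7,2'-oxirane]-3'-carboxylate (configured as 14; carbinol epimers) | OC(c1ccoc1)[C@]2(C)CC[C@@H]3[C@@H](C)OC(OC)[C@@]3(C)[C@]24O[C@@H]4C(=O)OC
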